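The decalin is opened at the ring-fusion bond C5–C10 and at C1–C2, so a single thermal intramolecular Diels–Alder reaction builds ring A (C1–C5, C10) as the cycloadduct and ring B (C5–C10) through the C6–C9 tether, fixing C1, C5 and C10 at once. It exploits the 1,4-placement of the C4 oxygen and the C1 side chain on ring A together with the anti C1-substituent/C10-methyl pair, which translate into a 2-siloxy diene (C2–C5) and a (Z)-β-methyl enone (C1=C10). The precursor is an acyclic triene carrying the C7 isopropenyl centre of (S)-limonene. The aryl group, C1′–H, the C4 carbinol, the C11 hydroxyl and the formyl groups are added afterwards.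

Key step: step 13

Remark (locants): every intermediate carries the decalin locants of the target, C1 (side-chain carbon) to C10 (methyl-bearing fusion carbon), C1′ for the future benzylic carbon and C11 for the carbinol carbon on C7; ring A = C1–C5 + C10, ring B = C5–C10.
Remark (missing carbon): the keto aldehyde from limonene has only one CH2 between C7 and its aldehyde carbon (C5), so C4 is supplied by a Wittig methoxymethylenation.
Remark (dienophile carbonyl): it is carried as an ester, then a Weinreb amide, and the isobutyl group is added last from isobutylmagnesium bromide, because syn cuprate addition is dependable for ynoates but not ynones and an isobutyl ketone would compete in the silyl dienol ether formation.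
Remark (work-up): organometallic steps are taken to end with an aqueous quench.

Step 1
Reactants: 1 (S)-(−)-limonene
Product: 2 (4S)-limonene 1,2-oxide (cis/trans mixture at the epoxide)
Conditions: mCPBA, CH2Cl2, 0 °C
Reagents that add atoms: 3-chloroperoxybenzoic acid (mCPBA), OOC(=O)c1cccc(Cl)c1
Why: Prilezhaev epoxidation is fastest at the electron-rich trisubstituted ring alkene and leaves the isopropenyl group, and the epoxide diastereomers do not matter because both epoxide carbons become carbonyl carbons.

Step 2
Reactants: 2 (4S)-limonene 1,2-oxide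
Product: 4 (3S)-6-oxo-3-(prop-1-en-2-yl)heptanal, via limonene-1,2-diol 3 (not isolated)
Conditions: H5IO6, THF/H2O, 0 °C → rt
Reagents that add atoms: water, O
Why: Acidic epoxide hydrolysis followed by Malaprade glycol cleavage opens the ring between the two oxygenated carbons, giving the methyl ketone (future C10 arm) and the aldehyde (future C5) without touching the stereocentre.

Step 3
Reactants: 4 (3S)-6-oxo-3-(prop-1-en-2-yl)heptanal
Product: 5 (5S)-8-methoxy-5-(prop-1-en-2-yl)oct-7-en-2-one (E/Z mixture)
Conditions: Ph3P(CH2OMe)Cl, KOtBu, THF, −78 → 0 °C (1.05 equiv of ylide added to 4)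
Reagents that add atoms: (methoxymethyl)triphenylphosphonium chloride, COC[P+](c1ccccc1)(c1ccccc1)c1ccccc1.[Cl-]
Why: Wittig methoxymethylenation is much faster at the aldehyde than at the methyl ketone at low temperature and supplies C4 as an enol ether that masks the homologated aldehyde through the next four steps.

Step 4
Reactants: 5 (5S)-8-methoxy-5-(prop-1-en-2-yl)oct-7-en-2-one
Product: 7 (4S)-1-methoxy-4-(prop-1-en-2-yl)oct-1-en-7-yne, via enol diethyl phosphate 6 (not isolated)
Conditions: LDA, THF, −78 °C; ClP(O)(OEt)2, −78 °C → rt; LDA (2.3 equiv), −78 °C → rt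
Reagents that add atoms: none
Why: In this enol phosphate elimination (Negishi alkyne synthesis) the kinetic terminal enolate of the methyl ketone is trapped as its enol phosphate and eliminated by LDA to the terminal alkyne, conditions that the enol ether and the isopropenyl group tolerate.

Step 5
Reactants: 7 (4S)-1-methoxy-4-(prop-1-en-2-yl)oct-1-en-7-yne
Product: 9 methyl (6S)-9-methoxy-6-(prop-1-en-2-yl)non-8-en-2-ynoate, via lithium acetylide 8 (not isolated)
Conditions: n-BuLi, THF, −78 °C; ClCO2Me, −78 → 0 °C
Reagents that add atoms: methyl chloroformate, COC(=O)Cl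
Why: C-acylation of a lithium acetylide by a chloroformate is the standard route to an alkynoate.

Step 6
Reactants: 9 methyl (6S)-9-methoxy-6-(prop-1-en-2-yl)non-8-en-2-ynoate
Product: 10 methyl (2Z,6S)-9-methoxy-3-methyl-6-(prop-1-en-2-yl)nona-2,8-dienoate
Conditions: Me2CuLi (from MeLi and CuI), THF, −78 °C; MeOH/H2O quench at −78 °C
Reagents that add atoms: lithium dimethylcuprate, [Li+].C[Cu-]C
Why: Syn carbocupration (Gilman conjugate addition) of the ynoate at −78 °C gives a configurationally stable alkenylcopper whose protonation leaves the new methyl cis to H and the tether cis to the ester, the (2Z) geometry the dienophile needs.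

Step 7
Reactants: 10 methyl (2Z,6S)-9-methoxy-3-methyl-6-(prop-1-en-2-yl)nona-2,8-dienoate
Product: 11 (2Z,6S)-N,9-dimethoxy-N,3-dimethyl-6-(prop-1-en-2-yl)nona-2,8-dienamide
Conditions: MeNH(OMe)·HCl, i-PrMgCl, THF, −20 → 0 °C
Reagents that add atoms: N,O-dimethylhydroxylamine hydrochloride, CNOC.Cl
Why: Aminolysis of the ester by the chloromagnesium amide (Weinreb amide synthesis) gives an acyl group that is not enolised in step 11 and accepts exactly one Grignard equivalent in step 12.

Step 8
Reactants: 11 (2Z,6S)-N,9-dimethoxy-N,3-dimethyl-6-(prop-1-en-2-yl)nona-2,8-dienamide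
Product: 12 (2Z,6S)-N-methoxy-N,3-dimethyl-9-oxo-6-(prop-1-en-2-yl)non-2-enamide
Conditions: 1 M HCl, THF, 0 °C → rt
Reagents that add atoms: water, O
Why: Mild acid hydrolysis of the methyl enol ether releases the homologated aldehyde (C4) under conditions that the Weinreb amide, the (Z)-alkene and the isopropenyl group should survive.

Step 9
Reactants: 12 (2Z,6S)-N-methoxy-N,3-dimethyl-9-oxo-6-(prop-1-en-2-yl)non-2-enamide
Product: 13 (2Z,6S)-9-hydroxy-N-methoxy-N,3-dimethyl-6-(prop-1-en-2-yl)undeca-2,10-dienamide (both C9 epimers)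
Conditions: vinylMgBr (1.1 equiv), THF, −78 °C
Reagents that add atoms: vinylmagnesium bromide, C=C[Mg]Br
Why: Grignard 1,2-addition is far faster at the aldehyde than at the hindered conjugated Weinreb amide at −78 °C, and the new carbinol centre is removed in step 10.

Step 10
Reactants: 13 (2Z,6S)-9-hydroxy-N-methoxy-N,3-dimethyl-6-(prop-1-en-2-yl)undeca-2,10-dienamide
Product: 14 (2Z,6S)-N-methoxy-N,3-dimethyl-9-oxo-6-(prop-1-en-2-yl)undeca-2,10-dienamide
Conditions: DMP, CH2Cl2, 0 °C → rt
Reagents that add atoms: none
Why: Dess–Martin oxidation turns the allylic alcohol into the vinyl ketone under near-neutral conditions that avoid Michael addition or polymerisation.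

Step 11
Reactants: 14 (2Z,6S)-N-methoxy-N,3-dimethyl-9-oxo-6-(prop-1-en-2-yl)undeca-2,10-dienamide
Product: 15 (2Z,6S,8Z)-9-[tert-butyl(dimethyl)silyl]oxy-N-methoxy-N,3-dimethyl-6-(prop-1-en-2-yl)undeca-2,8,10-trienamide
Conditions: TBSOTf, Et3N, CH2Cl2, −78 → 0 °C
Reagents that add atoms: tert-butyldimethylsilyl trifluoromethanesulfonate, CC(C)(C)[Si](C)(C)OS(=O)(=O)C(F)(F)F
Why: Soft enolisation (silyl triflate/amine) of the vinyl ketone can only occur at the C5 methylene and should give the thermodynamically preferred (Z)-silyl enol ether, with the tether trans to the vinyl group as the diene requires, while the Weinreb amide stays untouched.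

Step 12
Reactants: 15 (2Z,6S,8Z)-9-[tert-butyl(dimethyl)silyl]oxy-N-methoxy-N,3-dimethyl-6-(prop-1-en-2-yl)undeca-2,8,10-trienamide
Product: 16 (5Z,9S,11Z)-12-[tert-butyl(dimethyl)silyl]oxy-2,6-dimethyl-9-(prop-1-en-2-yl)tetradeca-5,11,13-trien-4-one
Conditions: i-BuMgBr, THF, −78 → 0 °C; pH 7 buffer
Reagents that add atoms: isobutylmagnesium bromide, CC(C)C[Mg]Br
Why: In this Weinreb ketone synthesis the chelated tetrahedral adduct stops at the ketone stage, the silyl dienol ether is inert to the Grignard reagent, and the enone is released only on neutral work-up so that its (Z) geometry is kept.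

Step 13
Reactants: 16 (5Z,9S,11Z)-12-[tert-butyl(dimethyl)silyl]oxy-2,6-dimethyl-9-(prop-1-en-2-yl)tetradeca-5,11,13-trien-4-one
Product: 17 1-[(1R,4aS,6S,8aS)-4-[tert-butyl(dimethyl)silyl]oxy-8a-methyl-6-(prop-1-en-2-yl)-1,2,4a,5,6,7,8,8a-octahydronaphthalen-1-yl]-3-methylbutan-1-one (trans-fused, C1 acyl anti to the C10 methyl)
Conditions: PhMe (0.01 M), BHT (cat.), 165 °C, sealed tube (silylated glass)
Reagents that add atoms: none
Why: This is a concerted, asynchronous intramolecular [4+2] cycloaddition in which the nucleophilic terminus C5 of the silyl dienol ether bonds to the enone β-carbon C10 ahead of the C2–C1 bond, so that the siloxy and acyl groups end 1,4 on ring A as the orbital polarities demand. The closest known reaction type is the thermal intramolecular Diels–Alder reaction of deca-1,7,9-trienes that carry a 2-siloxy diene and a terminally activated dienophile. Ring B (C5–C10) closes through the C6–C9 tether in a chair-like 6-exo-trig mode, and ring A (C1–C5, C10) closes as the six-membered cycloadduct ring in the usual boat-like array of the two π-systems. C1 relative to C10 is controlled by the (Z) geometry of the enone (suprafacial addition keeps the acyl group cis to C9, hence anti to the C10 methyl), C5 relative to C10 (trans fusion) by the acyl-exo transition state in which the tether leaves both π-systems equatorially with the C10 methyl and C1–H under the diene, and the absolute sense of all three by C7, whose isopropenyl group stays equatorial on the chair tether while the C10 methyl is axial. The selectivity needed is therefore acyl-exo addition (trans fusion) on the C7-equatorial face. It should be secured by the absence of a Lewis acid (which would enforce the acyl-endo, cis-fused mode), by the C4 siloxy group, which meets the C6–C7 bond in 1,3-allylic strain in the cis-fused chair with an axial diene, and by the (Z)-acyl group, which is pushed over ring B in the other cis-fused chair with an axial dienophile.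

Step 14
Reactants: 17 octalin silyl enol ether ketone; 18 1,3,5-trimethoxybenzene
Product: 21 C1′ tertiary benzylic alcohol (17 with C1′=O turned into C1′(OH)(2,4,6-trimethoxyphenyl), both carbinol epimers), via 2,4,6-trimethoxyphenyllithium 19 (not isolated), via dichloro(2,4,6-trimethoxyphenyl)cerium 20 (not isolated)
Conditions: 18, n-BuLi, THF, 0 °C → rt; CeCl3, −78 °C; then 17, −78 → −20 °C
Reagents that add atoms: none
Why: Ortho-lithiation of the arene between two methoxy groups and transmetalation to the weakly basic organocerium reagent allow 1,2-addition to the hindered C1′ ketone without enolisation or C1 epimerisation while C4 stays masked as the silyl enol ether, and the carbinol configuration is irrelevant because C1′ is ionised in step 15.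

Step 15
Reactants: 21 C1′ tertiary benzylic alcohol
Product: 22 (4S,4aR,7S,8aS)-4a-methyl-4-[(1R)-3-methyl-1-(2,4,6-trimethoxyphenyl)butyl]-7-(prop-1-en-2-yl)octahydronaphthalen-1(2H)-one (the C4 ketone)
Conditions: Et3SiH (excess), TFA, CH2Cl2, −40 → 0 °C
Reagents that add atoms: none
Why: In this ionic hydrogenation the 2,4,6-trimethoxybenzylic alcohol ionises under mild acid and the cation is trapped by the silane while the silyl enol ether is protodesilylated at C3 to the C4 ketone, and C1′ should come out (1′R) because the planar cation keeps C1–H in its plane next to the aryl group (1,3-allylic strain with an ortho methoxy group) with the isobutyl methylene over ring A, so that hydride enters from the C2 side, anti to C10 and its C9 methylene.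

Step 16
Reactants: 22 C4 ketone
Product: 23 (1R,4S,4aR,7S,8aS)-1,4a-dimethyl-4-[(1R)-3-methyl-1-(2,4,6-trimethoxyphenyl)butyl]-7-(prop-1-en-2-yl)decahydronaphthalen-1-ol (C4 hydroxyl axial, cis to the C10 methyl)
Conditions: MeMgBr, CeCl3, THF, −78 → 0 °C
Reagents that add atoms: methylmagnesium bromide, C[Mg]Br
Why: Cerium-mediated Grignard 1,2-addition to the C4 ketone should follow the equatorial trajectory because the axial one is blocked by the 1,3-diaxial C10 methyl group, giving the equatorial methyl and the axial hydroxyl cis to the C10 methyl as in the target.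

Step 17
Reactants: 23 C4 methyl carbinol
Product: 24 (1R,4S,4aR,7S,8aS)-7-(2-hydroxypropan-2-yl)-1,4a-dimethyl-4-[(1R)-3-methyl-1-(2,4,6-trimethoxyphenyl)butyl]decahydronaphthalen-1-ol
Conditions: Co(acac)2 (cat.), PhSiH3, O2, THF, rt
Reagents that add atoms: dioxygen, O=O
Why: Mukaiyama hydration (cobalt-catalysed hydrogen-atom transfer, oxygen trapping, reduction) converts the 1,1-disubstituted alkene with Markovnikov selectivity into the C11 tertiary alcohol, and no other alkene is left to compete.

Step 18
Reactants: 24 diol with the trimethoxyphenyl group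
Product: 26 5-[(1R)-1-[(1S,4R,4aS,6S,8aR)-4-hydroxy-6-(2-hydroxypropan-2-yl)-4,8a-dimethyldecahydronaphthalen-1-yl]-3-methylbutyl]-2,4,6-trimethoxybenzene-1,3-dicarbaldehyde, via monoformyl lithium hemiaminal 25 (not isolated)
Conditions: n-BuLi, TMEDA, THF, 0 °C; DMF, −78 → 0 °C; n-BuLi, 0 °C; DMF; H2O
Reagents that add atoms: N,N-dimethylformamide, CN(C)C=O
Why: Directed ortho-metalation/formylation at the two ring positions that each lie between two methoxy groups, run twice in one flask with the first formyl group protected in situ as its lithium hemiaminal, tolerates the two tertiary alcohols (as alkoxides) that Lewis-acidic formylations would destroy.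

Step 19
Reactants: 26 trimethoxy dialdehyde
Product: 27 5-[(1R)-1-[(1S,4R,4aS,6S,8aR)-4-hydroxy-6-(2-hydroxypropan-2-yl)-4,8a-dimethyldecahydronaphthalen-1-yl]-3-methylbutyl]-2,4,6-trihydroxybenzene-1,3-dicarbaldehyde (target)
Conditions: NaSEt, DMF, 120 °C; then 1 M HCl
Reagents that add atoms: none
Why: Nucleophilic (SN2) O-demethylation by thiolate is activated by the ortho/para formyl groups (each methoxy is a vinylogous methyl ester) and, being basic, spares the two tertiary alcohols that a boron trihalide would ionise.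

Compound list

1 | (S)-(−)-limonene | CC1=CC[C@@H](C(C)=C)CC1 | starting material
2 | (4S)-limonene 1,2-oxide (cis/trans mixture) | CC12OC1C[C@@H](C(C)=C)CC2 | intermediate
3 | (4S)-1-methyl-4-(prop-1-en-2-yl)cyclohexane-1,2-diol (limonene-1,2-diol) | CC1(O)C(O)C[C@@H](C(C)=C)CC1 | intermediate (not isolated)
4 | (3S)-6-oxo-3-(prop-1-en-2-yl)heptanal | O=CC[C@@H](C(C)=C)CCC(C)=O | intermediate
5 | (5S)-8-methoxy-5-(prop-1-en-2-yl)oct-7-en-2-one (E/Z mixture) | COC=CC[C@@H](C(C)=C)CCC(C)=O | intermediate
6 | diethyl (5S)-8-methoxy-5-(prop-1-en-2-yl)octa-1,7-dien-2-yl phosphate | COC=CC[C@@H](C(C)=C)CCC(=C)OP(=O)(OCC)OCC | intermediate (not isolated)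
7 | (4S)-1-methoxy-4-(prop-1-en-2-yl)oct-1-en-7-yne | COC=CC[C@@H](C(C)=C)CCC#C | intermediate
8 | lithium acetylide of 7 | COC=CC[C@@H](C(C)=C)CCC#C[Li] | intermediate (not isolated)
9 | methyl (6S)-9-methoxy-6-(prop-1-en-2-yl)non-8-en-2-ynoate | COC=CC[C@@H](C(C)=C)CCC#CC(=O)OC | intermediate
10 | methyl (2Z,6S)-9-methoxy-3-methyl-6-(prop-1-en-2-yl)nona-2,8-dienoate | COC(=O)/C=C(C)\CC[C@H](C(C)=C)CC=COC | intermediate
11 | (2Z,6S)-N,9-dimethoxy-N,3-dimethyl-6-(prop-1-en-2-yl)nona-2,8-dienamide | CON(C)C(=O)/C=C(C)\CC[C@H](C(C)=C)CC=COC | intermediate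
12 | (2Z,6S)-N-methoxy-N,3-dimethyl-9-oxo-6-(prop-1-en-2-yl)non-2-enamide | CON(C)C(=O)/C=C(C)\CC[C@H](C(C)=C)CCC=O | intermediate
13 | (2Z,6S)-9-hydroxy-N-methoxy-N,3-dimethyl-6-(prop-1-en-2-yl)undeca-2,10-dienamide (C9 epimers) | CON(C)C(=O)/C=C(C)\CC[C@H](C(C)=C)CCC(O)C=C | intermediate
14 | (2Z,6S)-N-methoxy-N,3-dimethyl-9-oxo-6-(prop-1-en-2-yl)undeca-2,10-dienamide | CON(C)C(=O)/C=C(C)\CC[C@H](C(C)=C)CCC(=O)C=C | intermediate
15 | (2Z,6S,8Z)-9-[tert-butyl(dimethyl)silyl]oxy-N-methoxy-N,3-dimethyl-6-(prop-1-en-2-yl)undeca-2,8,10-trienamide | CON(C)C(=O)/C=C(C)\CC[C@H](C(C)=C)C/C=C(\O[Si](C)(C)C(C)(C)C)C=C | intermediate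
16 | (5Z,9S,11Z)-12-[tert-butyl(dimethyl)silyl]oxy-2,6-dimethyl-9-(prop-1-en-2-yl)tetradeca-5,11,13-trien-4-one (cycloaddition precursor) | CC(C)CC(=O)/C=C(C)\CC[C@H](C(C)=C)C/C=C(\O[Si](C)(C)C(C)(C)C)C=C | intermediate
17 | 1-[(1R,4aS,6S,8aS)-4-[tert-butyl(dimethyl)silyl]oxy-8a-methyl-6-(prop-1-en-2-yl)-1,2,4a,5,6,7,8,8a-octahydronaphthalen-1-yl]-3-methylbutan-1-one (trans-fused cycloadduct) | CC(C)CC(=O)[C@@H]1CC=C(O[Si](C)(C)C(C)(C)C)[C@H]2C[C@@H](C(C)=C)CC[C@]12C | intermediate
18 | 1,3,5-trimethoxybenzene | COc1cc(OC)cc(OC)c1 | starting material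
19 | 2,4,6-trimethoxyphenyllithium | [Li]c1c(OC)cc(OC)cc1OC | intermediate (not isolated)
20 | dichloro(2,4,6-trimethoxyphenyl)cerium | Cl[Ce](Cl)c1c(OC)cc(OC)cc1OC | intermediate (not isolated)
21 | C1′ tertiary benzylic alcohol: 17 with C1′(OH)(2,4,6-trimethoxyphenyl) in place of C1′=O, both carbinol epimers | CC(C)CC(O)(c1c(OC)cc(OC)cc1OC)[C@@H]1CC=C(O[Si](C)(C)C(C)(C)C)[C@H]2C[C@@H](C(C)=C)CC[C@]12C | intermediate
22 | (4S,4aR,7S,8aS)-4a-methyl-4-[(1R)-3-methyl-1-(2,4,6-trimethoxyphenyl)butyl]-7-(prop-1-en-2-yl)octahydronaphthalen-1(2H)-one | CC(C)C[C@@H](c1c(OC)cc(OC)cc1OC)[C@@H]1CCC(=O)[C@H]2C[C@@H](C(C)=C)CC[C@]12C | intermediate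
23 | (1R,4S,4aR,7S,8aS)-1,4a-dimethyl-4-[(1R)-3-methyl-1-(2,4,6-trimethoxyphenyl)butyl]-7-(prop-1-en-2-yl)decahydronaphthalen-1-ol | CC(C)C[C@@H](c1c(OC)cc(OC)cc1OC)[C@@H]1CC[C@@](C)(O)[C@H]2C[C@@H](C(C)=C)CC[C@]12C | intermediate
24 | (1R,4S,4aR,7S,8aS)-7-(2-hydroxypropan-2-yl)-1,4a-dimethyl-4-[(1R)-3-methyl-1-(2,4,6-trimethoxyphenyl)butyl]decahydronaphthalen-1-ol | CC(C)C[C@@H](c1c(OC)cc(OC)cc1OC)[C@@H]1CC[C@@](C)(O)[C@H]2C[C@@H](C(C)(C)O)CC[C@]12C | intermediate
25 | monoformyl stage of 24 as its trilithium salt (lithium hemiaminal of the first aldehyde, two lithium alkoxides) | CC(C)C[C@@H](c1c(OC)cc(OC)c(C(O[Li])N(C)C)c1OC)[C@@H]1CC[C@@](C)(O[Li])[C@H]2C[C@@H](C(C)(C)O[Li])CC[C@]12C | intermediate (not isolated)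
26 | 5-[(1R)-1-[(1S,4R,4aS,6S,8aR)-4-hydroxy-6-(2-hydroxypropan-2-yl)-4,8a-dimethyldecahydronaphthalen-1-yl]-3-methylbutyl]-2,4,6-trimethoxybenzene-1,3-dicarbaldehyde | CC(C)C[C@@H](c1c(OC)c(C=O)c(OC)c(C=O)c1OC)[C@@H]1CC[C@@](C)(O)[C@H]2C[C@@H](C(C)(C)O)CC[C@]12C | intermediate
27 | 5-[(1R)-1-[(1S,4R,4aS,6S,8aR)-4-hydroxy-6-(2-hydroxypropan-2-yl)-4,8a-dimethyldecahydronaphthalen-1-yl]-3-methylbutyl]-2,4,6-trihydroxybenzene-1,3-dicarbaldehyde | CC(C)C[C@@H](c1c(O)c(C=O)c(O)c(C=O)c1O)[C@@H]1CC[C@@](C)(O)[C@H]2C[C@@H](C(C)(C)O)CC[C@]12C | target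

Total step count: 19. Longest linear sequence: 19 steps (1 → 27); 18 enters as purchased in step 14.

Steps most likely to fail

Step 13. The cycloaddition may run through the acyl-endo, cis-fused mode, or the enone may lose its (Z) geometry by thermal 1,5-hydrogen shift (dienolisation) before it cyclises. Base equilibration at C5 at the later C4-ketone stage cannot be relied on to repair this, because the axial C1 substituent makes the cis-fused epimer thermodynamically competitive. The fallback moves the cycloaddition one step earlier and sets out from 15. Heating 15 (PhMe, BHT, 180–200 °C) should give the N-methoxy-N-methyl amide cycloadduct F1. Its twisted amide group cannot dienolise in this way and is more strongly biased to the exo position. F1 is then treated with i-BuMgBr (THF, 0 °C) and the route is rejoined at 17.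

Step 15. Hydride capture by the benzylic cation may show poor facial selectivity, or proton loss from the cation and reduction of the isopropenyl group may intervene. The fallback replaces substrate-controlled hydride capture by catalyst-controlled alkene hydrogenation and sets out from 21.
- Catalytic TsOH in wet CH2Cl2 without silane dehydrates the benzylic alcohol towards the isobutyl methylene and cleaves the silyl enol ether, giving the trisubstituted aryl alkene ketone F2 (used as one geometric isomer after chromatography).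
- MeMgBr/CeCl3, as in step 16, gives the aryl alkene C4 carbinol F3.
- Mukaiyama hydration, as in step 17, should be much faster at the 1,1-disubstituted isopropenyl group than at the hindered trisubstituted aryl alkene and gives the aryl alkene diol F4.
- Asymmetric hydrogenation of F4 (H2, [Ir(cod)(L)]BArF with a chiral phosphinooxazoline L, ligand enantiomer chosen for the (1′R) product, CH2Cl2) returns to the route at 24.

Step 14. The hindered C1′ ketone may be enolised, or may simply not be attacked by the di-ortho-substituted aryl metal. The fallback replaces carbonyl addition by cross-coupling and sets out from 17.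
- KHMDS and PhNTf2 (THF, −78 °C) deprotonate the isobutyl methylene and give the enol triflate F5.
- Negishi coupling of F5 with 2,4,6-trimethoxyphenylzinc chloride F6 (from 19 and ZnCl2; Pd(OAc)2, SPhos, THF, 50 °C) gives the aryl alkene silyl enol ether F7.
- The conditions of step 15 (Et3SiH, TFA) protonate the alkene of F7 to the same benzylic cation and cleave the silyl enol ether, so the route is rejoined at 22.

Further compounds

F1 | step 13 | N-methoxy-N-methyl amide cycloadduct (amide analogue of 17) | CON(C)C(=O)[C@@H]1CC=C(O[Si](C)(C)C(C)(C)C)[C@H]2C[C@@H](C(C)=C)CC[C@]12C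
F2 | step 15 | aryl alkene ketone (C1′=CH–iPr alkene, C4 ketone) | CC(C)C=C(c1c(OC)cc(OC)cc1OC)[C@@H]1CCC(=O)[C@H]2C[C@@H](C(C)=C)CC[C@]12C
F3 | step 15 | aryl alkene C4 carbinol | CC(C)C=C(c1c(OC)cc(OC)cc1OC)[C@@H]1CC[C@@](C)(O)[C@H]2C[C@@H](C(C)=C)CC[C@]12C
F4 | step 15 | aryl alkene diol | CC(C)C=C(c1c(OC)cc(OC)cc1OC)[C@@H]1CC[C@@](C)(O)[C@H]2C[C@@H](C(C)(C)O)CC[C@]12C
F5 | step 14 | enol triflate of 17 (triflate cis to isopropyl) | CC(C)/C=C(\OS(=O)(=O)C(F)(F)F)[C@@H]1CC=C(O[Si](C)(C)C(C)(C)C)[C@H]2C[C@@H](C(C)=C)CC[C@]12C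
F6 | step 14 | 2,4,6-trimethoxyphenylzinc chloride | Cl[Zn]c1c(OC)cc(OC)cc1OC
F7 | step 14 | aryl alkene silyl enol ether | CC(C)/C=C(\c1c(OC)cc(OC)cc1OC)[C@@H]1CC=C(O[Si](C)(C)C(C)(C)C)[C@H]2C[C@@H](C(C)=C)CC[C@]12C
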